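**Strategy.** The route rests on cutting the trisubstituted C3=C4 olefin of the seven-membered oxepine ring, which lies between the O1–C2H2 ether arm and the benzylic C5H2 arm on adjacent carbons C9a and C5a of ring A. Ring-closing olefin metathesis of an O-methallyl/ortho-C-allyl diene forges this C=C bond and the oxepine ring in one operation, ethylene being the only co-product. The diene precursor is 3'-allyl-4'-O-methallyl-3-hydroxyphloretin, assembled without protecting groups from phloroglucinol and dihydrocaffeic acid by acylation, acidity-guided 4'-O-allylation, aromatic Claisen rearrangement (ring A is symmetric, so one ortho product) and 4'-O-methallylation.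

Key step: step 5

Remark: primed locants refer to ring A (the acylphloroglucinol ring) of the dihydrochalcone and unprimed locants to the catechol ring. The target has no stereocentre, and its ring olefin is cis by ring constraint.

**Step 1**
Reactants: 1 phloroglucinol; 2 3-(3,4-dihydroxyphenyl)propanoic acid
Product: 3 3-(3,4-dihydroxyphenyl)-1-(2,4,6-trihydroxyphenyl)propan-1-one (3-hydroxyphloretin)
Conditions: 1 (1.5 equiv), BF3·OEt2 (as solvent), 85 °C, Ar; then aq NaOAc
Reagents that add atoms: none
Why: Friedel–Crafts C-acylation of the highly nucleophilic phloroglucinol by the BF3-activated free acid should stop at the mono-ketone, because the product is deactivated as its boron chelate and the less electron-rich catechol ring of 2 cannot compete with excess 1.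

**Step 2**
Reactants: 3 3-hydroxyphloretin; 4 allyl bromide
Product: 5 1-[4-(allyloxy)-2,6-dihydroxyphenyl]-3-(3,4-dihydroxyphenyl)propan-1-one
Conditions: 4 (1.05 equiv), KHCO3 (1.5 equiv), DMF, 50 °C, Ar
Reagents that add atoms: none
Why: Williamson etherification in which hydrogencarbonate should ionise only the vinylogous-acid 4'-OH para to the ketone, while the hydrogen-bonded 2'/6'-OH and the less acidic catechol OH groups stay protonated, as in the selective 7-O-alkylation of 5,7-dihydroxyflavanones.

**Step 3**
Reactants: 5 4'-O-allyl ether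
Product: 7 1-(3-allyl-2,4,6-trihydroxyphenyl)-3-(3,4-dihydroxyphenyl)propan-1-one, via ortho-dienone 6 (not isolated)
Conditions: N,N-diethylaniline, 190 °C, sealed tube, Ar
Reagents that add atoms: none
Why: Aromatic Claisen rearrangement ([3,3]-sigmatropic shift to dienone 6, then tautomerisation) should give a single C-allyl product, because the ortho positions C3' and C5' are equivalent by the symmetry of ring A and the para position is blocked by the acyl group.

**Step 4**
Reactants: 7 3'-allyl-3-hydroxyphloretin; 8 3-bromo-2-methylprop-1-ene (methallyl bromide)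
Product: 9 1-{3-allyl-2,6-dihydroxy-4-[(2-methylprop-2-en-1-yl)oxy]phenyl}-3-(3,4-dihydroxyphenyl)propan-1-one
Conditions: 8 (1.05 equiv), KHCO3 (1.5 equiv), DMF, 50 °C, Ar
Reagents that add atoms: none
Why: The same acidity-guided Williamson etherification should apply, since the 4'-OH regenerated by the Claisen step is again the only hydroxyl ionised by hydrogencarbonate and the primary allylic bromide reacts by SN2 at oxygen.

**Step 5**
Reactants: 9 O-methallyl/C-allyl diene
Product: 10 1-(6,8-dihydroxy-3-methyl-2,5-dihydro-1-benzoxepin-7-yl)-3-(3,4-dihydroxyphenyl)propan-1-one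
Conditions: second-generation Grubbs catalyst (H2IMes)(PCy3)Cl2Ru=CHPh (5 mol%), degassed CH2Cl2 (0.005 M), 40 °C, Ar
Reagents that add atoms: none
Why: Ring-closing olefin metathesis: the ruthenium benzylidene should load onto the unhindered monosubstituted allyl terminus, the resulting alkylidene adds intramolecularly to the 1,1-disubstituted methallyl alkene through a ruthenacyclobutane, and cycloreversion delivers the C3=C4 double bond (sigma and pi components together) with loss of ethylene, which drives the equilibrium. The closest known reaction type is the metathetic closure of ortho-allylphenyl allyl ethers to 2,5-dihydro-1-benzoxepines. The seven-membered oxepine ring is closed by [2+2] cycloaddition/cycloreversion at the metal, giving an endocyclic olefin whose cis geometry is dictated by the ring. No stereocentre is created. The step needs cyclisation to win over intermolecular cross-metathesis and over allyl-to-propenyl isomerisation; the rigid ortho relationship of the two arms on ring A, high dilution and the reluctance of the methallyl alkene to homodimerise should secure this, and the free phenols and the aryl ketone should be tolerated by the catalyst.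

**Compound list**
1 | phloroglucinol (benzene-1,3,5-triol) | Oc1cc(O)cc(O)c1 | starting material
2 | 3-(3,4-dihydroxyphenyl)propanoic acid (dihydrocaffeic acid) | OC(=O)CCc1ccc(O)c(O)c1 | starting material
3 | 3-(3,4-dihydroxyphenyl)-1-(2,4,6-trihydroxyphenyl)propan-1-one (3-hydroxyphloretin) | O=C(CCc1ccc(O)c(O)c1)c1c(O)cc(O)cc1O | intermediate
4 | allyl bromide (3-bromoprop-1-ene) | C=CCBr | starting material
5 | 1-[4-(allyloxy)-2,6-dihydroxyphenyl]-3-(3,4-dihydroxyphenyl)propan-1-one | C=CCOc1cc(O)c(C(=O)CCc2ccc(O)c(O)c2)c(O)c1 | intermediate
6 | 6-allyl-4-[3-(3,4-dihydroxyphenyl)propanoyl]-3,5-dihydroxycyclohexa-2,4-dien-1-one (transient ortho-dienone, racemic) | C=CCC1C(=O)C=C(O)C(C(=O)CCc2ccc(O)c(O)c2)=C1O | intermediate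
7 | 1-(3-allyl-2,4,6-trihydroxyphenyl)-3-(3,4-dihydroxyphenyl)propan-1-one | C=CCc1c(O)cc(O)c(C(=O)CCc2ccc(O)c(O)c2)c1O | intermediate
8 | 3-bromo-2-methylprop-1-ene (methallyl bromide) | CC(=C)CBr | starting material
9 | 1-{3-allyl-2,6-dihydroxy-4-[(2-methylprop-2-en-1-yl)oxy]phenyl}-3-(3,4-dihydroxyphenyl)propan-1-one | CC(=C)COc1cc(O)c(C(=O)CCc2ccc(O)c(O)c2)c(O)c1CC=C | intermediate
10 | 1-(6,8-dihydroxy-3-methyl-2,5-dihydro-1-benzoxepin-7-yl)-3-(3,4-dihydroxyphenyl)propan-1-one | CC1=CCc2c(cc(O)c(C(=O)CCc3ccc(O)c(O)c3)c2O)OC1 | target

**Total step count:** 5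
**Longest linear sequence:** 5 steps (1 → 3 → 5 → 7 → 9 → 10)

**Steps most likely to fail**

Step 2. The risk is loss of site selectivity: alkylation may spill over to the catechol or the 2'/6'-hydroxyls, dialkylation may occur, and the electron-rich catechol may oxidise in the basic medium. The fallback sets out from 3 and masks the catechol before any alkylation. Heating 3 with dichlorodiphenylmethane in diphenyl ether at 175 °C should give the catechol ketal 3-(2,2-diphenyl-1,3-benzodioxol-5-yl)-1-(2,4,6-trihydroxyphenyl)propan-1-one F1. Allylation of F1 with 4 and KHCO3 in DMF should then give 1-[4-(allyloxy)-2,6-dihydroxyphenyl]-3-(2,2-diphenyl-1,3-benzodioxol-5-yl)propan-1-one F2. Claisen rearrangement of F2 in N,N-diethylaniline at 190 °C should give 1-(3-allyl-2,4,6-trihydroxyphenyl)-3-(2,2-diphenyl-1,3-benzodioxol-5-yl)propan-1-one F3. Hydrolysis of the ketal in AcOH/H2O (4:1) at reflux, before any acid-sensitive oxepine exists, returns the route at 7.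

Step 4. The risk is the same erosion of site selectivity, now at a 4'-hydroxyl flanked by the allyl group, so that competing etherification of the catechol or over-alkylation becomes more likely. The fallback sets out from 7 and replaces the anionic halide displacement by a neutral Mitsunobu etherification with 2-methylprop-2-en-1-ol, PPh3 and diisopropyl azodicarboxylate in THF at 0 °C. No phenoxide or catecholate is generated, and only the most acidic hydroxyl should be engaged by the betaine. It returns at 9, and no compound outside the compound list arises (entry F0).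

Step 5. The risks are catalyst deactivation by the polyphenol, allyl-to-propenyl isomerisation followed by ring-contracting metathesis, and oligomerisation instead of cyclisation. The fallback sets out from 9 and runs the ring closure on a fully capped substrate. Ac2O, pyridine and catalytic DMAP should give the tetraacetate 4-{3-[2,6-diacetoxy-3-allyl-4-(2-methylallyloxy)phenyl]-3-oxopropyl}-1,2-phenylene diacetate F4. Ring-closing metathesis of F4 with second-generation Grubbs catalyst (H2IMes)(PCy3)Cl2Ru=CHPh in CH2Cl2 at 40 °C should give the benzoxepine tetraacetate 4-[3-(6,8-diacetoxy-3-methyl-2,5-dihydro-1-benzoxepin-7-yl)-3-oxopropyl]-1,2-phenylene diacetate F5. Methanolysis with catalytic K2CO3 in degassed MeOH at 0 °C returns the route at 10.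

**Further compounds**
F1 | step 2 | 3-(2,2-diphenyl-1,3-benzodioxol-5-yl)-1-(2,4,6-trihydroxyphenyl)propan-1-one | O=C(CCc1ccc2OC(c3ccccc3)(c3ccccc3)Oc2c1)c1c(O)cc(O)cc1O
F2 | step 2 | 1-[4-(allyloxy)-2,6-dihydroxyphenyl]-3-(2,2-diphenyl-1,3-benzodioxol-5-yl)propan-1-one | C=CCOc1cc(O)c(C(=O)CCc2ccc3OC(c4ccccc4)(c4ccccc4)Oc3c2)c(O)c1
F3 | step 2 | 1-(3-allyl-2,4,6-trihydroxyphenyl)-3-(2,2-diphenyl-1,3-benzodioxol-5-yl)propan-1-one | C=CCc1c(O)cc(O)c(C(=O)CCc2ccc3OC(c4ccccc4)(c4ccccc4)Oc3c2)c1O
F0 | step 4 | none | none
F4 | step 5 | 4-{3-[2,6-diacetoxy-3-allyl-4-(2-methylallyloxy)phenyl]-3-oxopropyl}-1,2-phenylene diacetate | CC(=C)COc1cc(OC(C)=O)c(C(=O)CCc2ccc(OC(C)=O)c(OC(C)=O)c2)c(OC(C)=O)c1CC=C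
F5 | step 5 | 4-[3-(6,8-diacetoxy-3-methyl-2,5-dihydro-1-benzoxepin-7-yl)-3-oxopropyl]-1,2-phenylene diacetate | CC1=CCc2c(cc(OC(C)=O)c(C(=O)CCc3ccc(OC(C)=O)c(OC(C)=O)c3)c2OC(C)=O)OC1
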